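At early times the first readings of these runs give us the orders, and the later readings show how the rate fades.

| flask | starting material | free catalyst | time |
|---|---|---|---|
| theta | 0.250 M | 0.00250 M |  |
| gamma | 0.100 M | 0.00250 M |  |
| delta | 0.750 M | 0.00250 M |  |
| zeta | 0.250 M | 0.00370 M |  |
| alpha | 0.750 M | 0.00250 M | 33 min |

- theta run (time / min: [target] / M): 6.6: 0.030; 13: 0.062; 20: 0.089; 26: 0.107; 33: 0.135
- gamma run (time / min: [target] / M): 6.6: 0.019; 13: 0.042; 20: 0.052; 26: 0.064; 33: 0.071
- delta run (time / min: [target] / M): 6.6: 0.056; 13: 0.104; 20: 0.139; 26: 0.169; 33: 0.199
- zeta run (time / min: [target] / M): 6.6: 0.069; 13: 0.130; 20: 0.167; 26: 0.193; 33: 0.217

(readings scatter by 0.004 M)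

- Overall: starting material -> target, with free catalyst as catalyst.
- Constant volume, constant temperature.
- The analysis sees a species whether free or bound.
- An order is taken over about fifteen percent of the charge, up and down.

- apparent order in [starting material] of the starting rate, round the charge of the theta run (the rate where two percent of its starting material have turned into target) (one fixed amount of target, the same in the runs compared)
- apparent order in [free catalyst] of the starting rate, round the charge of the theta run (the rate where two percent of its starting material have turned into target)
- the gamma run starts with 0.150 M less of starting material than the theta run, and with no target. Compared where both hold the same amount of starting material, once fifteen percent of what the gamma run was charged with has turned into target, is the gamma run faster, slower or alike (within a tenth)?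
- target in the alpha run at 33 min, as a share of the starting material charged

The first readings of the delta and theta runs give an order of 0.568 in [starting material], and those of the zeta and theta runs give 2.12 in [free catalyst]. The delta run then slows by more than its used starting material explains: with an order of 0.5, its late rate is 0.606 of its early rate. Our reading of this is the fade amount, 0.386 M, the target over which the rate at fixed [starting material] falls in a straight line towards zero.

At the matched point, the gamma run has made 0.0150 M of target and the theta run 0.165 M. We therefore expect the gamma run to be faster by a factor of 1.68. The alpha run has the delta recipe, so the delta reading at 33 min gives 26.5%.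

The forecast, which says “activity is being lost with time or turnover”, gave 0.5 (0.38 to 0.62), 2 (1.7 to 2.3), faster and 26.5% (25.3% to 27.7%).

The simulation gives 0.55, 2.0, faster and 26.9%, so the forecast held on each.

    free catalyst + starting material ⇌ catalyst-substrate complex, settled at all times (0.8540 M⁻¹)
    catalyst-substrate complex + free catalyst → target + 2 free catalyst (11100 M⁻¹ min⁻¹)
    catalyst-substrate complex → spent catalyst + starting material (0.07980 min⁻¹)
    2 starting material ⇌ idle substrate dimer, settled at all times (4.940 M⁻¹)

At each fork, a catalyst-substrate complex either meets free catalyst and gives target or turns into spent catalyst (deactivation). At the start of the alpha run, the two fast equilibria leave 0.230 M of unbound starting material and 0.00209 M of free catalyst, so the first happens 291 times for each time of the second. At 26.9%, the fade amount leaves the alpha run 47.8% of its starting rate at fixed [starting material]. Carried to the gamma and theta runs, it gave 1.68, and the flask gives 1.6. With the path to spent catalyst removed, that ratio becomes 1.0.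

The readings are simulated for an exercise; the scatter is artificial.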